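The cyclohexene ring C1–C6 (p-menthane numbering: C1 methyl, C3 pyranone, C4 isopropyl) is a Diels–Alder retron, because the C1=C2 olefin lies opposite the C4–C5 edge. One catalytic enantioselective [4+2] cycloaddition of a prenal-derived 1-silyloxy-3-methylbutadiene with 2-isopropylacrolein closes the ring through C5–C6 and C3–C4. It places the olefin and the methyl group and fixes C4 absolutely as a quaternary centre whose formyl group is a traceless activator. Stereoretentive rhodium decarbonylation unveils the C4–H centre. Ionisation of the allylic C3–O bond then lets the nucleophilic ring carbon of 4-hydroxy-6-styryl-2-pyranone add anti to the isopropyl group. The key-step precursors are two acyclic aldehyde derivatives of five and six carbons.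

Key step: step 3

Assumption: the facial sense of the catalyst in step 3 is taken from its known behaviour with other 2-substituted acroleins. Both antipodes of the catalyst are available from D- and L-tryptophan.

Step 1
Reactants: 1 3-methylbut-2-enal (prenal)
Product: 2 (E)-tert-butyl(dimethyl)[(3-methylbuta-1,3-dien-1-yl)oxy]silane
Conditions: TBSOTf, Et3N, Et2O, 0 °C to rt
Reagents that add atoms: tert-butyldimethylsilyl triflate (TBSOTf), CC(C)(C)[Si](C)(C)OS(=O)(=O)C(F)(F)F
Why: Soft enolisation (silyl dienol ether formation): O-silylation of the enal acidifies the γ-methyl protons, Et3N removes one, and the extended (E)-dienol ether should result.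

Step 2
Reactants: 3 3-methylbutanal (isovaleraldehyde)
Product: 4 3-methyl-2-methylidenebutanal (2-isopropylacrolein)
Conditions: aq HCHO (37 %), pyrrolidine (10 mol %), EtCO2H (10 mol %), i-PrOH, 45 °C
Reagents that add atoms: formaldehyde, C=O
Why: Amine-catalysed Mannich condensation–elimination (α-methylenation of an aldehyde) puts the CH2 group that becomes C5 on the α-carbon that becomes C4.

Step 3
Reactants: 2 (E)-tert-butyl(dimethyl)[(3-methylbuta-1,3-dien-1-yl)oxy]silane, 4 3-methyl-2-methylidenebutanal
Product: 5 (1S,2S)-2-[(tert-butyldimethylsilyl)oxy]-4-methyl-1-(propan-2-yl)cyclohex-3-ene-1-carbaldehyde (silyloxy and formyl groups cis)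
Conditions: (4R)-2-butyl-4-(1H-indol-3-ylmethyl)-3-tosyl-1,3,2-oxazaborolidin-5-one (20 mol %), CH2Cl2–toluene, −78 to −40 °C
Reagents that add atoms: none
Why: The boron Lewis acid binds the formyl oxygen of 4 and lowers its LUMO, so that 2 and 4 combine in a concerted, asynchronous, normal-electron-demand [4+2] cycloaddition in which bonding between C5 (enal β-carbon) and C6 (free diene terminus) runs ahead of C3–C4 bonding. The closest known reaction type is the oxazaborolidinone-catalysed enantioselective Diels–Alder reaction of 2-substituted acroleins with oxygenated acyclic dienes. The only new ring, cyclohexene C1–C6, closes by suprafacial–suprafacial addition, and the former central diene bond becomes the C1=C2 olefin of the target. C4 is controlled by the catalyst, whose indole ring stacks on one face of the bound enal so that the diene should reach only the open Cα face and give the (S)-configured quaternary centre. C3 follows from the (E)-geometry of 2 and an endo-formyl transition state (O and CHO cis), but it is only a relay that is ionised in step 7, so an exo adduct, which has the same C4, would converge. The step needs ortho/para regioselectivity and C=C over C=O chemoselectivity: the 1-silyloxy and 3-methyl donors both put the largest HOMO coefficient on C6, and the only moderately activated diene should leave the hindered formyl group untouched.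

Step 4
Reactants: 5 (1S,2S)-2-[(tert-butyldimethylsilyl)oxy]-4-methyl-1-(propan-2-yl)cyclohex-3-ene-1-carbaldehyde
Product: 6 tert-butyl(dimethyl){[(1R,6R)-3-methyl-6-(propan-2-yl)cyclohex-2-en-1-yl]oxy}silane (trans-piperitol silyl ether)
Conditions: RhCl(PPh3)3 (1.1 equiv), PhCN, 130 °C
Reagents that add atoms: none
Why: Tsuji–Wilkinson decarbonylation: formyl C–H oxidative addition to monovalent rhodium, CO extrusion and C–H reductive elimination all take place on one face, so H should replace CHO with retention and reveal the C4 centre of the target (the descriptors change only through CIP priorities), while silyl ether and trisubstituted olefin are inert.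

Step 5
Reactants: 7 4-hydroxy-6-methyl-2H-pyran-2-one, 8 benzaldehyde
Product: 10 4-hydroxy-6-(2-hydroxy-2-phenylethyl)-2H-pyran-2-one (racemic), via dilithio dianion 9 (not isolated)
Conditions: LiN(iPr)2 (2.2 equiv), THF, −78 °C; then 8; aq HCl
Reagents that add atoms: none
Why: Dianion aldol addition: after O-deprotonation the second base equivalent removes a vinylogous 6-methyl proton, and the more reactive carbanion site adds to the aldehyde; the carbinol centre is racemic and is erased in step 6.

Step 6
Reactants: 10 4-hydroxy-6-(2-hydroxy-2-phenylethyl)-2H-pyran-2-one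
Product: 11 4-hydroxy-6-[(E)-2-phenylethenyl]-2H-pyran-2-one
Conditions: p-TsOH·H2O (cat.), toluene, reflux, water separator
Reagents that add atoms: none
Why: Acid-catalysed E1 dehydration through the benzylic cation should give the fully conjugated, thermodynamically preferred (E)-styryl olefin.

Step 7
Reactants: 6 tert-butyl(dimethyl){[(1R,6R)-3-methyl-6-(propan-2-yl)cyclohex-2-en-1-yl]oxy}silane, 11 4-hydroxy-6-[(E)-2-phenylethenyl]-2H-pyran-2-one
Product: 13 4-hydroxy-3-[(1R,6R)-3-methyl-6-(propan-2-yl)cyclohex-2-en-1-yl]-6-[(E)-2-phenylethenyl]-2H-pyran-2-one (target), via menthenyl cation 12 (not isolated)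
Conditions: Bi(OTf)3 (5 mol %), CH2Cl2–MeNO2, 0 °C
Reagents that add atoms: none
Why: Lewis-acid-catalysed SN1 allylation of a cyclic 1,3-dicarbonyl-type nucleophile (Friedel–Crafts-type terpenylation): loss of silanol gives cation 12, which the pyranone carbon between the two oxygenated carbons should attack at the secondary terminus C3 and anti to the neighbouring isopropyl group, so the C4 centre sets C3 trans, while O-allylation and attack at the tertiary terminus are reversible under the acid.

Compound list
1 | 3-methylbut-2-enal | CC(C)=CC=O | starting material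
2 | (E)-tert-butyl(dimethyl)[(3-methylbuta-1,3-dien-1-yl)oxy]silane | CC(=C)/C=C/O[Si](C)(C)C(C)(C)C | intermediate
3 | 3-methylbutanal | CC(C)CC=O | starting material
4 | 3-methyl-2-methylidenebutanal | CC(C)C(=C)C=O | intermediate
5 | (1S,2S)-2-[(tert-butyldimethylsilyl)oxy]-4-methyl-1-(propan-2-yl)cyclohex-3-ene-1-carbaldehyde | CC1=C[C@H](O[Si](C)(C)C(C)(C)C)[C@@](C=O)(C(C)C)CC1 | intermediate
6 | tert-butyl(dimethyl){[(1R,6R)-3-methyl-6-(propan-2-yl)cyclohex-2-en-1-yl]oxy}silane | CC1=C[C@H](O[Si](C)(C)C(C)(C)C)[C@@H](C(C)C)CC1 | intermediate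
7 | 4-hydroxy-6-methyl-2H-pyran-2-one | Cc1cc(O)cc(=O)o1 | starting material
8 | benzaldehyde | O=Cc1ccccc1 | starting material
9 | dilithio dianion of 7 (4-oxide and 6-methylene carbanion) | [Li+].[Li+].[CH2-]c1cc([O-])cc(=O)o1 | intermediate
10 | 4-hydroxy-6-(2-hydroxy-2-phenylethyl)-2H-pyran-2-one (racemic) | OC(Cc1cc(O)cc(=O)o1)c1ccccc1 | intermediate
11 | 4-hydroxy-6-[(E)-2-phenylethenyl]-2H-pyran-2-one | O=c1cc(O)cc(/C=C/c2ccccc2)o1 | intermediate
12 | p-menth-1-en-3-yl cation with the C4 centre of 6 unchanged | CC1=C[CH+][C@@H](C(C)C)CC1 | intermediate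
13 | 4-hydroxy-3-[(1R,6R)-3-methyl-6-(propan-2-yl)cyclohex-2-en-1-yl]-6-[(E)-2-phenylethenyl]-2H-pyran-2-one | CC1=C[C@H](c2c(O)cc(/C=C/c3ccccc3)oc2=O)[C@@H](C(C)C)CC1 | target

Total step count: 7. Longest linear sequence: 4 steps (1, 3, 4, 7).

Steps most likely to fail

**Step 4.**
- What may go wrong: CO extrusion at the congested quaternary carbon may be too slow. The tertiary alkyl–rhodium species may also lose a β-hydrogen and drain material into menthadienes.
- The fallback replaces the organometallic extrusion by a radical chain. It sets out from 2 and 4.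
- The cycloaddition of step 3 is run with the antipodal catalyst (4S)-2-butyl-4-(1H-indol-3-ylmethyl)-3-tosyl-1,3,2-oxazaborolidin-5-one and should give the mirror-image aldehyde F1.
- Pinnick oxidation (NaClO2, NaH2PO4, 2-methylbut-2-ene, t-BuOH–H2O) gives the carboxylic acid F2.
- 1-Hydroxypyridine-2(1H)-thione, DCC and DMAP give the thiohydroxamate ester F3.
- Barton reductive decarboxylation (t-BuSH, hν, toluene) passes through a planar C4 radical. This radical should accept hydrogen anti to the neighbouring silyloxy group and give the cis silyl ether F4, whose C4 centre is that of 6.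
- Under the conditions of step 7, F4 ionises and the fallback comes back to the route at 12.

**Step 3.**
- What may go wrong: the bulky α-isopropyl group may slow the cycloaddition so much that Lewis-acid cleavage of the silyl dienol ether or a vinylogous Mukaiyama–Michael addition takes over. Facial discrimination may also be poor.
- The fallback uses a two-point-binding dienophile without a quaternary centre and builds the isopropyl group afterwards. The same two ring bonds are still formed in the cycloaddition. It sets out from 2.
- The dienophile is 3-acryloyl-1,3-oxazolidin-2-one. The catalyst is divalent copper, Cu(SbF6)2 with 2,2'-(propane-2,2-diyl)bis[(4S)-4-tert-butyl-4,5-dihydrooxazole] (10 mol %, CH2Cl2). This should give the trans imide F5.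
- Me(MeO)NH·HCl and AlMe3 give the N-methoxy-N-methylamide F6.
- MeMgBr gives the methyl ketone F7.
- Wittig methylenation (Ph3P=CH2, THF) gives the isopropenyl compound F8.
- H2 (1 atm) over RhCl(PPh3)3 in benzene should saturate only the 1,1-disubstituted olefin, which brings the fallback back to the route at 6.

**Step 7.**
- What may go wrong: competing O-allylation, attack at the tertiary allyl terminus, or acid-induced addition of the free 4-hydroxy group to the C1=C2 olefin after the coupling.
- The fallback replaces the free cation by a stereospecific metal-bound allyl unit. It sets out from 6.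
- Bu4NF in THF gives trans-piperitol F9, and ClCO2Me with pyridine gives the methyl carbonate F10.
- Tsuji–Trost allylation of 11 follows (Pd(PPh3)4, 5 mol %, THF, 50 °C). Zerovalent palladium ionises anti to the carbonate and the soft pyranone nucleophile attacks anti to the metal at the less substituted terminus.
- The net retention gives the trans product, and the fallback comes back to the route at 13.

Further compounds
F1 | step 4 | (1R,2R)-2-[(tert-butyldimethylsilyl)oxy]-4-methyl-1-(propan-2-yl)cyclohex-3-ene-1-carbaldehyde (enantiomer of 5) | CC1=C[C@@H](O[Si](C)(C)C(C)(C)C)[C@](C=O)(C(C)C)CC1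
F2 | step 4 | (1R,2R)-2-[(tert-butyldimethylsilyl)oxy]-4-methyl-1-(propan-2-yl)cyclohex-3-ene-1-carboxylic acid | CC1=C[C@@H](O[Si](C)(C)C(C)(C)C)[C@](C(=O)O)(C(C)C)CC1
F3 | step 4 | 2-thioxopyridin-1(2H)-yl (1R,2R)-2-[(tert-butyldimethylsilyl)oxy]-4-methyl-1-(propan-2-yl)cyclohex-3-ene-1-carboxylate | CC1=C[C@@H](O[Si](C)(C)C(C)(C)C)[C@](C(=O)ON2C=CC=CC2=S)(C(C)C)CC1
F4 | step 4 | tert-butyl(dimethyl){[(1S,6R)-3-methyl-6-(propan-2-yl)cyclohex-2-en-1-yl]oxy}silane (cis-piperitol silyl ether) | CC1=C[C@@H](O[Si](C)(C)C(C)(C)C)[C@@H](C(C)C)CC1
F5 | step 3 | 3-({(1S,2S)-2-[(tert-butyldimethylsilyl)oxy]-4-methylcyclohex-3-en-1-yl}carbonyl)-1,3-oxazolidin-2-one (trans) | CC1=C[C@H](O[Si](C)(C)C(C)(C)C)[C@@H](C(=O)N2CCOC2=O)CC1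
F6 | step 3 | (1S,2S)-2-[(tert-butyldimethylsilyl)oxy]-N-methoxy-N,4-dimethylcyclohex-3-ene-1-carboxamide | CC1=C[C@H](O[Si](C)(C)C(C)(C)C)[C@@H](C(=O)N(C)OC)CC1
F7 | step 3 | 1-{(1S,2S)-2-[(tert-butyldimethylsilyl)oxy]-4-methylcyclohex-3-en-1-yl}ethan-1-one | CC1=C[C@H](O[Si](C)(C)C(C)(C)C)[C@@H](C(C)=O)CC1
F8 | step 3 | tert-butyl(dimethyl){[(1S,6R)-3-methyl-6-(prop-1-en-2-yl)cyclohex-2-en-1-yl]oxy}silane (trans) | CC1=C[C@H](O[Si](C)(C)C(C)(C)C)[C@@H](C(C)=C)CC1
F9 | step 7 | (1R,6R)-3-methyl-6-(propan-2-yl)cyclohex-2-en-1-ol (trans-piperitol) | CC1=C[C@H](O)[C@@H](C(C)C)CC1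
F10 | step 7 | methyl (1R,6R)-3-methyl-6-(propan-2-yl)cyclohex-2-en-1-yl carbonate | CC1=C[C@H](OC(=O)OC)[C@@H](C(C)C)CC1
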